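**Plan**
- Retrosynthetic cuts, in order: the aryl–C2 bond of the oxolane (C2 traced back to a carboxyl group), the benzoate C–O bond, the C3–C4 ring bond together with the C–O bond of the 3-methyl carbon (borylative 1,6-enyne cyclisation), the alkyne–aryl bond, and the propargylic ether C–O bond.
- Forward: the open chain is assembled on (R)-but-3-ene-1,2-diol. One palladium step closes the oxolane (the only ring made), sets the (Z)-benzylidene and places boron, then OH, on the future ester carbon. Esterification, oxidation of the C2 hydroxymethyl group to CO2H, arylation and desilylation follow.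
- Enabling feature: oxolane C2 is bonded to the ring oxygen O1, so a carboxyl group at C2 is an α-alkoxy acid. Its decarboxylation gives an O1-stabilised radical held in the five-membered ring next to the C3 stereocentre. Both aryl rings are the same 4-hydroxy-3-methoxyphenyl unit, so one aryl iodide (2) serves as alkyne partner and as organozinc source.
- Stereochemistry: C2 of the chiral-pool diol directs C3 (trans) during cyclisation. C2 is then erased as a radical and rebuilt trans to C3 in the arylation. The alkene geometry comes from syn addition of H and C across the alkyne.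

Key step: step 10

Remark: the alkene insertion of step 5 is assumed to run 2,3-trans (C2 substituent pseudo-equatorial); this fixes (R)-3 as the starting diol, and (S)-3 would be used if the cis course prevailed.

**Step 1**
Reactants: 1 4-iodo-2-methoxyphenol
Product: 2 (4-iodo-2-methoxyphenoxy)tri(propan-2-yl)silane
Conditions: iPr3SiCl, imidazole, DMF, rt
Reagents that add atoms: triisopropylsilyl chloride, CC(C)[Si](Cl)(C(C)C)C(C)C
Why: Imidazole-promoted O-silylation of the phenol should give a bulky aryl silyl ether that withstands the later base, palladium, organozinc and buffered HF conditions.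

**Step 2**
Reactants: 3 (2R)-but-3-ene-1,2-diol
Product: 4 (2R)-1-[tert-butyl(dimethyl)silyl]oxybut-3-en-2-ol
Conditions: tBuMe2SiCl (1.0 equiv), imidazole, CH2Cl2, −20 to 0 °C
Reagents that add atoms: tert-butyldimethylsilyl chloride, CC(C)(C)[Si](C)(C)Cl
Why: Silylation should occur selectively at the primary hydroxyl on steric grounds (mono-protection of a 1,2-diol), leaving the stereocentre untouched.

**Step 3**
Reactants: 4 (2R)-1-[tert-butyl(dimethyl)silyl]oxybut-3-en-2-ol; 5 3-bromoprop-1-yne
Product: 6 tert-butyl-dimethyl-[(2R)-2-(prop-2-yn-1-yloxy)but-3-en-1-yl]oxysilane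
Conditions: NaH, Bu4NI (cat.), THF/DMF, −20 to 0 °C, bromide present before the base
Reagents that add atoms: none
Why: Williamson etherification of the secondary alkoxide with the reactive propargylic bromide at low temperature should outrun 1,2-silyl migration, and the stereocentre is not involved.

**Step 4**
Reactants: 6 propargyl ether; 2 aryl iodide
Product: 7 tert-butyl-[(2R)-2-[3-[3-methoxy-4-tri(propan-2-yl)silyloxyphenyl]prop-2-yn-1-yloxy]but-3-en-1-yl]oxy-dimethylsilane
Conditions: Pd(PPh3)2Cl2 (3 mol %), CuI (5 mol %), Et3N, THF, rt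
Reagents that add atoms: none
Why: Sonogashira coupling of a terminal alkyne with an aryl iodide proceeds at room temperature and should leave the silyl ethers, the allylic ether and the vinyl group untouched.

**Step 5**
Reactants: 7 aryl 1,6-enyne
Product: 9 [(2R,3S,4Z)-2-[[tert-butyl(dimethyl)silyl]oxymethyl]-4-[[3-methoxy-4-tri(propan-2-yl)silyloxyphenyl]methylidene]oxolan-3-yl]methanol, via pinacol boronate 8 (not isolated)
Conditions: Pd(OAc)2 (5 mol %), B2pin2 (1.2 equiv), MeOH (1 equiv), toluene, 50 °C; then NaBO3·4H2O, THF/H2O, rt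
Reagents that add atoms: sodium perborate, [Na+].[O-]OB=O (oxygen of the new hydroxyl); bis(pinacolato)diboron, CC1(C)OB(OC1(C)C)B1OC(C)(C)C(C)(C)O1 (boron of 8 only)
Why: Palladium-catalysed borylative enyne cyclisation (syn-hydropalladation of the alkyne by a hydride of divalent palladium with Pd at the propargylic carbon, 5-exo-trig insertion of the vinyl group, transmetalation with B2pin2, C–B reductive elimination) followed by retentive perborate oxidation should fix the (Z)-benzylidene through syn addition of H and C and set C3 trans to the pseudo-equatorial C2 silyloxymethyl group by 1,2-induction, the minor cis isomer being removed by chromatography at the alcohol stage.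

**Step 6**
Reactants: 10 4-hydroxybenzoic acid
Product: 12 4-tri(propan-2-yl)silyloxybenzoic acid, via silyl ester 11 (not isolated)
Conditions: iPr3SiCl (2.3 equiv), imidazole, DMF, rt; then K2CO3, THF/MeOH/H2O, rt; work-up at pH 4
Reagents that add atoms: triisopropylsilyl chloride, CC(C)[Si](Cl)(C(C)C)C(C)C
Why: Exhaustive silylation followed by carbonate hydrolysis of the far more labile silyl ester should leave the aryl silyl ether in place.

**Step 7**
Reactants: 9 oxolanylmethanol; 12 4-tri(propan-2-yl)silyloxybenzoic acid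
Product: 13 [(2R,3S,4Z)-2-[[tert-butyl(dimethyl)silyl]oxymethyl]-4-[[3-methoxy-4-tri(propan-2-yl)silyloxyphenyl]methylidene]oxolan-3-yl]methyl 4-tri(propan-2-yl)silyloxybenzoate
Conditions: EDC·HCl, DMAP (cat.), CH2Cl2, rt
Reagents that add atoms: none
Why: Steglich-type carbodiimide esterification of an unhindered primary alcohol should proceed without touching either stereocentre or the alkene.

**Step 8**
Reactants: 13 silyl-protected ester
Product: 14 [(2R,3S,4Z)-2-(hydroxymethyl)-4-[[3-methoxy-4-tri(propan-2-yl)silyloxyphenyl]methylidene]oxolan-3-yl]methyl 4-tri(propan-2-yl)silyloxybenzoate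
Conditions: HF·pyridine, pyridine, THF, 0 °C to rt
Reagents that add atoms: none
Why: Buffered HF·pyridine should cleave the primary alkyl silyl ether much faster than the bulky aryl silyl ethers, in a medium too weakly acidic to ionise the allylic ring ether or protonate the styrene.

**Step 9**
Reactants: 14 primary alcohol
Product: 16 (2R,3S,4Z)-4-[[3-methoxy-4-tri(propan-2-yl)silyloxyphenyl]methylidene]-3-[[4-tri(propan-2-yl)silyloxybenzoyl]oxymethyl]oxolane-2-carboxylic acid, via aldehyde 15 (not isolated)
Conditions: TEMPO (20 mol %), PhI(OAc)2 (2.5 equiv), MeCN/H2O, rt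
Reagents that add atoms: water, O
Why: Nitroxyl-catalysed oxidation with PhI(OAc)2 in aqueous acetonitrile should take the alcohol through the aldehyde hydrate to the α-alkoxy acid, as is routine for uronic acids, and any epimerisation at C2 is harmless because that centre is erased in step 10.

**Step 10**
Reactants: 16 oxolane-2-carboxylic acid; 2 aryl iodide
Product: 20 [(2R,3S,4Z)-2-[3-methoxy-4-tri(propan-2-yl)silyloxyphenyl]-4-[[3-methoxy-4-tri(propan-2-yl)silyloxyphenyl]methylidene]oxolan-3-yl]methyl 4-tri(propan-2-yl)silyloxybenzoate, via phthalimidoyl ester 17 (not isolated), via arylmagnesium chloride 18 (not isolated), via arylzinc chloride 19 (not isolated)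
Conditions: 16, N-hydroxyphthalimide, iPrN=C=NiPr, DMAP (cat.), CH2Cl2, rt, filter, evaporate; separately 2, iPrMgCl·LiCl, THF, −20 to 0 °C, then ZnCl2; combine with NiCl2·(MeOCH2CH2OMe) (20 mol %), 4,4'-di-tert-butyl-2,2'-bipyridine (40 mol %), THF/DMF, rt, dark
Reagents that add atoms: N-hydroxyphthalimide, O=C1c2ccccc2C(=O)N1O (in 17 only); iPrMgCl·LiCl, CC(C)[Mg]Cl.[Li+].[Cl-] (Mg and Cl of 18 only); ZnCl2, Cl[Zn]Cl (Zn and Cl of 19 only)
Why: A monovalent aryl-nickel species formed from 19 transfers one electron to ester 17, whose radical anion loses phthalimide anion and CO2 to leave the C2 radical; this recombines with aryl-nickel (divalent) to give a trivalent alkyl(aryl)nickel that forms the aryl–C2 bond by reductive elimination. The closest known reaction type is the nickel-catalysed decarboxylative Negishi arylation of redox-active esters of α-alkoxy acids such as oxolane-2-carboxylic acid. No ring is closed, since the oxolane is already in place. The new stereocentre C2 arises from a radical flattened by conjugation with the O1 lone pair, so its earlier configuration is irrelevant, and the bulky aryl-nickel unit should be taken up on the face opposite the C3 aroyloxymethyl group, giving the 2,3-trans (2R) isomer, which is also the more stable one. The step needs radical capture to outrun ring opening and addition to the styrene: 3-exo closure onto C4 would create a bicyclo[2.1.0] skeleton, the O1–C5 bond lies in the nodal plane of the radical, the benzylidene is trisubstituted, the ester and silyl ethers are inert to arylzinc, and the absence of light leaves the (Z)-alkene unisomerised.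

**Step 11**
Reactants: 20 tris-silyl ether
Product: 21 [(2R,3S,4Z)-2-(4-hydroxy-3-methoxyphenyl)-4-[(4-hydroxy-3-methoxyphenyl)methylidene]oxolan-3-yl]methyl 4-hydroxybenzoate
Conditions: Bu4NF, AcOH (1:1), THF, 0 °C
Reagents that add atoms: none
Why: Fluoride should cleave the three aryl silyl ethers while acetic acid buffers the phenoxides, so the benzoate ester, the benzylic ether stereocentre at C2 and the alkene stay untouched.

**Compound list**
1 | 4-iodo-2-methoxyphenol | COc1cc(I)ccc1O | starting material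
2 | (4-iodo-2-methoxyphenoxy)tri(propan-2-yl)silane | COc1cc(I)ccc1O[Si](C(C)C)(C(C)C)C(C)C | intermediate
3 | (2R)-but-3-ene-1,2-diol | C=C[C@@H](O)CO | starting material
4 | (2R)-1-[tert-butyl(dimethyl)silyl]oxybut-3-en-2-ol | C=C[C@@H](O)CO[Si](C)(C)C(C)(C)C | intermediate
5 | 3-bromoprop-1-yne | C#CCBr | starting material
6 | tert-butyl-dimethyl-[(2R)-2-(prop-2-yn-1-yloxy)but-3-en-1-yl]oxysilane | C=C[C@@H](OCC#C)CO[Si](C)(C)C(C)(C)C | intermediate
7 | tert-butyl-[(2R)-2-[3-[3-methoxy-4-tri(propan-2-yl)silyloxyphenyl]prop-2-yn-1-yloxy]but-3-en-1-yl]oxy-dimethylsilane | C=C[C@@H](OCC#Cc1ccc(O[Si](C(C)C)(C(C)C)C(C)C)c(OC)c1)CO[Si](C)(C)C(C)(C)C | intermediate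
8 | tert-butyl-[[(2R,3R,4Z)-4-[[3-methoxy-4-tri(propan-2-yl)silyloxyphenyl]methylidene]-3-[(4,4,5,5-tetramethyl-1,3,2-dioxaborolan-2-yl)methyl]oxolan-2-yl]methoxy]-dimethylsilane | COc1cc(/C=C2\CO[C@@H](CO[Si](C)(C)C(C)(C)C)[C@@H]2CB3OC(C)(C)C(C)(C)O3)ccc1O[Si](C(C)C)(C(C)C)C(C)C | intermediate
9 | [(2R,3S,4Z)-2-[[tert-butyl(dimethyl)silyl]oxymethyl]-4-[[3-methoxy-4-tri(propan-2-yl)silyloxyphenyl]methylidene]oxolan-3-yl]methanol | COc1cc(/C=C2\CO[C@@H](CO[Si](C)(C)C(C)(C)C)[C@@H]2CO)ccc1O[Si](C(C)C)(C(C)C)C(C)C | intermediate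
10 | 4-hydroxybenzoic acid | O=C(O)c1ccc(O)cc1 | starting material
11 | tri(propan-2-yl)silyl 4-tri(propan-2-yl)silyloxybenzoate | CC(C)[Si](OC(=O)c1ccc(O[Si](C(C)C)(C(C)C)C(C)C)cc1)(C(C)C)C(C)C | intermediate
12 | 4-tri(propan-2-yl)silyloxybenzoic acid | O=C(O)c1ccc(O[Si](C(C)C)(C(C)C)C(C)C)cc1 | intermediate
13 | [(2R,3S,4Z)-2-[[tert-butyl(dimethyl)silyl]oxymethyl]-4-[[3-methoxy-4-tri(propan-2-yl)silyloxyphenyl]methylidene]oxolan-3-yl]methyl 4-tri(propan-2-yl)silyloxybenzoate | COc1cc(/C=C2\CO[C@@H](CO[Si](C)(C)C(C)(C)C)[C@@H]2COC(=O)c2ccc(O[Si](C(C)C)(C(C)C)C(C)C)cc2)ccc1O[Si](C(C)C)(C(C)C)C(C)C | intermediate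
14 | [(2R,3S,4Z)-2-(hydroxymethyl)-4-[[3-methoxy-4-tri(propan-2-yl)silyloxyphenyl]methylidene]oxolan-3-yl]methyl 4-tri(propan-2-yl)silyloxybenzoate | COc1cc(/C=C2\CO[C@@H](CO)[C@@H]2COC(=O)c2ccc(O[Si](C(C)C)(C(C)C)C(C)C)cc2)ccc1O[Si](C(C)C)(C(C)C)C(C)C | intermediate
15 | [(2R,3S,4Z)-2-formyl-4-[[3-methoxy-4-tri(propan-2-yl)silyloxyphenyl]methylidene]oxolan-3-yl]methyl 4-tri(propan-2-yl)silyloxybenzoate | COc1cc(/C=C2\CO[C@@H](C=O)[C@@H]2COC(=O)c2ccc(O[Si](C(C)C)(C(C)C)C(C)C)cc2)ccc1O[Si](C(C)C)(C(C)C)C(C)C | intermediate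
16 | (2R,3S,4Z)-4-[[3-methoxy-4-tri(propan-2-yl)silyloxyphenyl]methylidene]-3-[[4-tri(propan-2-yl)silyloxybenzoyl]oxymethyl]oxolane-2-carboxylic acid | COc1cc(/C=C2\CO[C@@H](C(=O)O)[C@@H]2COC(=O)c2ccc(O[Si](C(C)C)(C(C)C)C(C)C)cc2)ccc1O[Si](C(C)C)(C(C)C)C(C)C | intermediate
17 | (1,3-dioxoisoindol-2-yl) (2R,3S,4Z)-4-[[3-methoxy-4-tri(propan-2-yl)silyloxyphenyl]methylidene]-3-[[4-tri(propan-2-yl)silyloxybenzoyl]oxymethyl]oxolane-2-carboxylate | COc1cc(/C=C2\CO[C@@H](C(=O)ON3C(=O)c4ccccc4C3=O)[C@@H]2COC(=O)c2ccc(O[Si](C(C)C)(C(C)C)C(C)C)cc2)ccc1O[Si](C(C)C)(C(C)C)C(C)C | intermediate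
18 | chloro-[3-methoxy-4-tri(propan-2-yl)silyloxyphenyl]magnesium (LiCl complex) | COc1cc([Mg]Cl)ccc1O[Si](C(C)C)(C(C)C)C(C)C | intermediate
19 | chloro-[3-methoxy-4-tri(propan-2-yl)silyloxyphenyl]zinc | COc1cc([Zn]Cl)ccc1O[Si](C(C)C)(C(C)C)C(C)C | intermediate
20 | [(2R,3S,4Z)-2-[3-methoxy-4-tri(propan-2-yl)silyloxyphenyl]-4-[[3-methoxy-4-tri(propan-2-yl)silyloxyphenyl]methylidene]oxolan-3-yl]methyl 4-tri(propan-2-yl)silyloxybenzoate | COc1cc(/C=C2\CO[C@@H](c3ccc(O[Si](C(C)C)(C(C)C)C(C)C)c(OC)c3)[C@@H]2COC(=O)c2ccc(O[Si](C(C)C)(C(C)C)C(C)C)cc2)ccc1O[Si](C(C)C)(C(C)C)C(C)C | intermediate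
21 | [(2R,3S,4Z)-2-(4-hydroxy-3-methoxyphenyl)-4-[(4-hydroxy-3-methoxyphenyl)methylidene]oxolan-3-yl]methyl 4-hydroxybenzoate | COc1cc(/C=C2\CO[C@@H](c3ccc(O)c(OC)c3)[C@@H]2COC(=O)c2ccc(O)cc2)ccc1O | target

**Step count**
Total: 11 steps. Longest linear sequence: 9 steps (3 → 4 → 6 → 7 → 9 → 13 → 14 → 16 → 20 → 21; steps 2, 3, 4, 5, 7, 8, 9, 10, 11).

**Steps most likely to fail**

1. Step 10. The capture of the C2 radical by aryl-nickel may show poor facial selectivity. The α-alkoxy radical may also be oxidised to the oxocarbenium ion, which loses H3 and aromatises to a furan, and low-valent nickel may insert into the allylic C5–O bond. The fallback replaces the radical coupling by a polar one and sets out from 16. Oxidative decarboxylation with Pb(OAc)4 and pyridine in THF should give [(3S,4Z)-2-acetyloxy-4-[[3-methoxy-4-tri(propan-2-yl)silyloxyphenyl]methylidene]oxolan-3-yl]methyl 4-tri(propan-2-yl)silyloxybenzoate F1 as a mixture of C2 epimers. Aryl iodide 2 is converted through 18 with B(OMe)3 and then briefly with aqueous KHF2 into potassium trifluoro-[3-methoxy-4-tri(propan-2-yl)silyloxyphenyl]borate F2. BF3·OEt2 in MeCN/CH2Cl2 at −40 °C should ionise F1, and ipso transfer of the aryl group of F2 to C2, anti to the C3 substituent, returns the route at 20. The low temperature is meant to keep the cation from losing H3.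

2. Step 5. The alkene insertion may give poor 2,3-diastereoselectivity, the alkylpalladium may undergo β-hydride elimination to a diene before borylation, and hydropalladation may place palladium on the aryl-bearing carbon. The fallback is a titanocene-mediated radical cyclisation and sets out from 6. Epoxidation of the vinyl group with mCPBA should give tert-butyl-dimethyl-[(2S)-2-(oxiran-2-yl)-2-(prop-2-yn-1-yloxy)ethoxy]silane F3 as both oxirane epimers, which converge later. Sonogashira coupling with 2 should give the epoxy aryl alkyne tert-butyl-[(2S)-2-[3-[3-methoxy-4-tri(propan-2-yl)silyloxyphenyl]prop-2-yn-1-yloxy]-2-(oxiran-2-yl)ethoxy]-dimethylsilane F4. Cp2TiCl (trivalent titanium, made from Cp2TiCl2 and zinc) in THF opens the epoxide to the secondary radical, which closes 5-exo-dig onto the alkyne trans to the C2 substituent and returns the route at 9 after protonolysis. This termination does not fix the alkene geometry, so the benzylidene isomers would be equilibrated with catalytic iodine toward the less strained (Z) isomer.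

3. Step 3. The silyl group may migrate from the primary to the secondary oxygen in the alkoxide, so that the wrong hydroxyl is propargylated. The fallback forms the ether before any silyl group is present and sets out from 2. Sonogashira coupling with prop-2-yn-1-ol should give 3-[3-methoxy-4-tri(propan-2-yl)silyloxyphenyl]prop-2-yn-1-ol F5. Palladium-catalysed dynamic kinetic asymmetric allylic etherification of racemic 2-vinyloxirane with F5 (Pd2(dba)3·CHCl3, the antipode of N,N'-(cyclohexane-1,2-diyl)bis[2-(diphenylphosphino)benzamide] that delivers the (R)-ether, BEt3 cat., CH2Cl2) should give (2R)-2-[3-[3-methoxy-4-tri(propan-2-yl)silyloxyphenyl]prop-2-yn-1-yloxy]but-3-en-1-ol F6. Silylation with tBuMe2SiCl and imidazole returns the route at 7.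

**Further compounds**
F1 | step 10 | [(3S,4Z)-2-acetyloxy-4-[[3-methoxy-4-tri(propan-2-yl)silyloxyphenyl]methylidene]oxolan-3-yl]methyl 4-tri(propan-2-yl)silyloxybenzoate (both C2 epimers) | COc1cc(/C=C2\COC(OC(C)=O)[C@@H]2COC(=O)c2ccc(O[Si](C(C)C)(C(C)C)C(C)C)cc2)ccc1O[Si](C(C)C)(C(C)C)C(C)C
F2 | step 10 | potassium trifluoro-[3-methoxy-4-tri(propan-2-yl)silyloxyphenyl]borate | COc1cc([B-](F)(F)F)ccc1O[Si](C(C)C)(C(C)C)C(C)C.[K+]
F3 | step 5 | tert-butyl-dimethyl-[(2S)-2-(oxiran-2-yl)-2-(prop-2-yn-1-yloxy)ethoxy]silane (both oxirane epimers) | C1OC1[C@@H](OCC#C)CO[Si](C)(C)C(C)(C)C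
F4 | step 5 | tert-butyl-[(2S)-2-[3-[3-methoxy-4-tri(propan-2-yl)silyloxyphenyl]prop-2-yn-1-yloxy]-2-(oxiran-2-yl)ethoxy]-dimethylsilane (both oxirane epimers) | C1OC1[C@@H](OCC#Cc2ccc(O[Si](C(C)C)(C(C)C)C(C)C)c(OC)c2)CO[Si](C)(C)C(C)(C)C
F5 | step 3 | 3-[3-methoxy-4-tri(propan-2-yl)silyloxyphenyl]prop-2-yn-1-ol | COc1cc(C#CCO)ccc1O[Si](C(C)C)(C(C)C)C(C)C
F6 | step 3 | (2R)-2-[3-[3-methoxy-4-tri(propan-2-yl)silyloxyphenyl]prop-2-yn-1-yloxy]but-3-en-1-ol | C=C[C@@H](OCC#Cc1ccc(O[Si](C(C)C)(C(C)C)C(C)C)c(OC)c1)CO
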